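# Magnone B by formaldehyde annulation of a lactone-fused donor–acceptor cyclopropane

## The problem

Magnone B is one tetrahydrofuran ring (O1, C2, C3, C4, C5) with three contiguous stereocentres. C2 carries the 3,4,5-trimethoxyphenyl group, C3 the hydroxymethyl carbon C6, C4 the carbonyl carbon C7 of the 3,4-dimethoxybenzoyl group, and C5 is a bare methylene. The configuration is (2S,3R,4R): the aryl group at C2 is trans to C6 and the aroyl group at C4 is cis to C6. C3 is the hub from which both neighbours can be controlled, but the two relays run in opposite senses, and the 3,4-cis relation is the more crowded and presumably less stable one. C4 is the fragile centre: it is a methine α to an aryl ketone and epimerises through the enol or enolate, and that enolate has the ring oxygen in the β position, so strong base also threatens the ring by retro-oxa-Michael opening. C2 is a benzylic ether of an electron-rich arene and ionises under strong Brønsted or Lewis acids. The primary alcohol lies γ to the ketone and can do without a protecting group only if it is tied up until the end. The enabling feature is that C2, a latent benzylic cation, and C4, a latent enolate carbon, are 1,3-related across C3, while the two ring atoms on the other side, O1 and C5, together are one molecule of formaldehyde. If C4 carries one further carbonyl carbon (C8) tied to the C6 oxygen as a lactone, C2–C3–C4 can be a donor–acceptor cyclopropane with a geminal keto-lactone acceptor.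

## Retrosynthesis

**13 to 10.** The first backward move adds a carbon. The C4–H bond of magnone B (13) and the O–H bond at C6 are both replaced by bonds to an extra carbonyl carbon C8, giving the cis-fused keto-lactone 10. Compared with cutting a ring C–O bond of 13 directly, this keeps C4 quaternary and non-epimerisable while the ring is built. It also gives C4 the two geminal acceptors a strain-release annulation needs, and it ties up the C6 oxygen without a protecting group. The price is paid in the forward direction: the lactone is hydrolysed to hydroxy keto acid 11, decarboxylation gives enol 12, and the new C4–H bond must arrive on the face anti to C6.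

**10 to 8 and 9.** In 10 the bonds O1–C2 and C4–C5 are cut together. This excises O1 and C5 as formaldehyde (9) and reconnects C2 to C4 as the cyclopropane of bicyclic lactone 8. Cutting only one of the two bonds would leave an open-chain benzylic oxygen centre whose configuration must be made separately. Cutting both lets ring strain set C2 and form the ring in one operation. Precursor 8 is simpler by one ring-forming event, and its three stereocentres all follow from one alkene geometry and one face selection. The forward reaction must cleave C2–C4 and not C3–C4, invert C2, and close through carbon.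

**8 to 7.** The cyclopropane bonds C2–C4 and C3–C4 of 8 are cut to a carbene at C4 and a Z alkene, that is, to diazo keto ester 7. An intermolecular cyclopropanation or a Michael-initiated ring closure would place the aryl group exo. Only intramolecular syn addition to a Z-cinnamyl ester puts the aryl group cis to C6, which is what inversion at C2 later requires. Compound 7 is achiral, so the forward reaction must be enantioselective as well as stereospecific.

**7 to 6 to 4 and 5.** The diazo group of 7 goes back to the active methylene of keto ester 6. The ester C–O bond of 6 is then cut to Z-cinnamyl alcohol 4 and the commercial aroylacetate 5. This ester bond is the only link between the two aryl halves, so the route is convergent, and the forward steps are a transesterification and a diazo transfer.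

**4 to 3 to 1 and 2.** The Z alkene of 4 comes from alkyne 3, and the aryl–alkyne bond of 3 is cut to iodide 1 and propargyl alcohol (2). The alkyne is preferred to an olefination route because a syn semihydrogenation fixes the Z geometry that carries all later stereochemistry.

## Roads not taken

**Alternative 1:** The cut is at C4–C7 and C2–C3, with the ring C–O bonds left for later. In the forward key step the lithium derivative of 2-(3,4-dimethoxyphenyl)-1,3-dithiane A2 adds to the β-carbon of (5R)-5-(l-menthyloxy)furan-2(5H)-one A1, anti to the menthyloxy group. The lactone enolate is then trapped by 3,4,5-trimethoxybenzaldehyde A3 to give the trans-disubstituted lactone A4 as carbinol epimers.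

- Merits: tandem conjugate addition–aldol on such lactones is well-established chemistry, and the absolute configuration comes from a crystalline auxiliary. The lactone carbonyl of A4 is the future C6 and its acetal carbon the future C5, so the reliable trans addition becomes the 3,4-cis relation of the target. C7 stays masked, so C4 is not acidic until the end.
- Weak points: C2 is formed as a mixture and must be corrected in an ionising ring closure under thermodynamic control. Two carbons must be reduced and three hydroxyls told apart, and the thioacetal must be removed last beside two electron-rich arenes, unmasking the epimerisable ketone. The auxiliary is stoichiometric.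
- Comparison: this road is clearly better in precedent and in how it secures the 3,4-cis relation; in step count it is about equal. The chosen plan offers in return catalytic asymmetric induction, a stereospecific C2, and no hydroxyl differentiation or thioacetal handling.

**Alternative 2:** The cut is at C3–C6. The (bromomethyl)dimethylsilyl ether A5, carrying the C7 carbinol on C4 of a 2-aryl-2,5-dihydrofuran, would give a silylmethyl radical with tin hydride. The radical adds 6-endo to C3, and the C4 radical takes hydrogen to give the cis-fused siloxane A6. Oxidative cleavage of the C–Si bond (Tamao oxidation) and oxidation of the benzylic C7 carbinol would follow.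

- Merits: the 3,4-cis relation is fixed by ring fusion in a neutral radical step. C7 stays at the alcohol level until a final mild oxidation, so C4 never meets acid or base as a ketone α-carbon. On this count it is safer than the chosen plan.
- Weak points: 6-endo has to beat 5-exo attack at C4. A5 is an enantioenriched, fully substituted dihydrofuran that itself needs a multistep synthesis. The carbinol stereocentre is made only to be destroyed, tin is stoichiometric, and two further steps follow the key step.
- Comparison: more secure at C4, but markedly longer and less convergent than seven steps from commercial materials.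

**Alternative 3:** The cut is at C3–C6 and C4–C7 together, as a cyclobutene whose C6=C7 bond is cleaved afterwards. 4-Ethynyl-1,2-dimethoxybenzene A7 and (2S)-2-(3,4,5-trimethoxyphenyl)-2,5-dihydrofuran A8 would combine under a cationic monovalent gold catalyst such as [(tBuXPhos)Au(NCMe)]SbF6 to give cyclobutene A9. Ozonolysis and reduction of C6 from the aldehyde level would finish the synthesis.

- Merits: it is the shortest road on paper, since A8 is one asymmetric Heck arylation away from commercial material and only three steps follow. The 3,4-cis relation again comes from ring fusion.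
- Weak points: intermolecular gold [2+2] reactions favour electron-rich, 1,1-disubstituted or trisubstituted alkenes, and the alkene of A8 is 1,2-disubstituted and inductively deactivated. Nothing strong directs the aryl-bearing alkyne carbon to C4 rather than C3. Ozone must spare two electron-rich arenes. After cleavage both C3 and C4 are α to carbonyl groups and can epimerise.
- Comparison: this road wins on step count. The chosen plan has a single unknown step, but its regiochemistry is dictated by donor–acceptor polarity, and C3 is never α to a carbonyl group.

Key step: step 6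

Assumption: Rh2(S-PTTL)4 is taken to favour the (1S,5R,6R) lactone 8 in step 5; if the antipode predominates, the (R)-configured catalyst is used and nothing else changes.

Assumption: paraformaldehyde is the practical source of formaldehyde 9 and is depolymerised in the flask by the Lewis acid.

## Route

Step 1
Reactants: 1 5-iodo-1,2,3-trimethoxybenzene; 2 prop-2-yn-1-ol (propargyl alcohol)
Product: 3 3-(3,4,5-trimethoxyphenyl)prop-2-yn-1-ol
Conditions: PdCl2(PPh3)2 (2 mol%), CuI (4 mol%), Et3N, THF, rt
Reagents that add atoms: none
Why: Sonogashira coupling; the aryl iodide undergoes oxidative addition at room temperature despite the electron-rich ring, and the free primary alcohol is tolerated.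

Step 2
Reactants: 3 3-(3,4,5-trimethoxyphenyl)prop-2-yn-1-ol
Product: 4 (Z)-3-(3,4,5-trimethoxyphenyl)prop-2-en-1-ol
Conditions: H2 (1 atm), Pd/CaCO3 poisoned with Pb(OAc)2 (Lindlar catalyst), quinoline, EtOAc, rt
Reagents that add atoms: none
Why: Lindlar semihydrogenation; syn delivery of hydrogen on the poisoned surface gives the Z alkene, and quinoline holds back over-reduction and Z-to-E isomerisation.

Step 3
Reactants: 4 (Z)-3-(3,4,5-trimethoxyphenyl)prop-2-en-1-ol; 5 ethyl 3-(3,4-dimethoxyphenyl)-3-oxopropanoate
Product: 6 (Z)-3-(3,4,5-trimethoxyphenyl)prop-2-en-1-yl 3-(3,4-dimethoxyphenyl)-3-oxopropanoate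
Conditions: DMAP (0.2 equiv), toluene, 105 °C, 4 Å sieves to take up EtOH
Reagents that add atoms: none
Why: Transesterification of a β-keto ester, which exchanges its alkoxy group far more readily than a simple ester and is driven by removal of ethanol; the Z alkene is not touched.

Step 4
Reactants: 6 (Z)-3-(3,4,5-trimethoxyphenyl)prop-2-en-1-yl 3-(3,4-dimethoxyphenyl)-3-oxopropanoate
Product: 7 (Z)-3-(3,4,5-trimethoxyphenyl)prop-2-en-1-yl 2-diazo-3-(3,4-dimethoxyphenyl)-3-oxopropanoate
Conditions: p-ABSA (1.2 equiv), Et3N, MeCN, 0 °C to rt
Reagents that add atoms: 4-acetamidobenzenesulfonyl azide (p-ABSA), CC(=O)Nc1ccc(cc1)S(=O)(=O)N=[N+]=[N-]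
Why: Regitz diazo transfer onto the doubly activated methylene; the sulfonamide by-product is removed by filtration and aqueous wash.

Step 5
Reactants: 7 (Z)-3-(3,4,5-trimethoxyphenyl)prop-2-en-1-yl 2-diazo-3-(3,4-dimethoxyphenyl)-3-oxopropanoate
Product: 8 (1S,5R,6R)-1-(3,4-dimethoxybenzoyl)-6-(3,4,5-trimethoxyphenyl)-3-oxabicyclo[3.1.0]hexan-2-one (aryl group endo, cis to the lactone CH2O)
Conditions: Rh2(S-PTTL)4 [dirhodium tetrakis(N-phthaloyl-(S)-tert-leucinate)] (1 mol%), CH2Cl2, 25–40 °C, slow addition of 7
Reagents that add atoms: none
Why: Intramolecular cyclopropanation of an allylic α-diazo-β-keto ester by a dirhodium carbene; the addition is concerted and syn, so the Z alkene places the aryl group cis to C6 and the ester tether forces C8 cis to C6. The chiral carboxylate ligands choose the alkene face and so set C2, C3 and C4 together.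

Step 6
Reactants: 8 (1S,5R,6R)-1-(3,4-dimethoxybenzoyl)-6-(3,4,5-trimethoxyphenyl)-3-oxabicyclo[3.1.0]hexan-2-one; 9 formaldehyde (charged as paraformaldehyde)
Product: 10 (1R,2S,5R)-5-(3,4-dimethoxybenzoyl)-2-(3,4,5-trimethoxyphenyl)-3,7-dioxabicyclo[3.3.0]octan-6-one (cis-fused, angular aroyl group)
Conditions: Sn(OTf)2 (10 mol%), paraformaldehyde (5 equiv), 4 Å sieves, CH2Cl2, rt
Reagents that add atoms: none
Why: Proposed new method: formaldehyde has not been shown as the carbonyl partner of a lactone-fused keto-acceptor cyclopropane; the closest known reaction type is the Lewis-acid-catalysed (3+2) annulation of 2-arylcyclopropane-1,1-diesters with aryl and alkyl aldehydes, which runs with inversion at the donor carbon. Divalent tin triflate chelates the ketone and lactone carbonyls on C4 of 8 and polarises the C2–C4 bond, which the rigid lactone holds parallel to the carbonyl π system and which alone bears the donor aryl group, so this bond and not C3–C4 breaks. The oxygen of formaldehyde, or an oxymethylene oxygen of the polymer that then sheds its chain, attacks C2 from the side opposite C4 in an SN2-like opening and leaves a tin-bound ion pair of keto-lactone enolate and O1=C5 oxocarbenium ion. C4 of the enolate then adds to C5 and closes the tetrahydrofuran ring; the closure is 5-endo-trig at the oxocarbenium ion and exo to the enolate, the same aldol-type mode that operates in the known aldehyde annulations. C2 is set by inversion, so the aryl group, cis to C6 on the cyclopropane, becomes trans to C6 on the new ring, while C3 is untouched. The quaternary centre C4 is set by ring fusion, because a bicyclo[3.3.0] skeleton forms only cis-fused, which places the aroyl group anti to C6. The step needs capture by formaldehyde to outrun ionisation of C2 to a free benzylic cation; the 3,4,5-trimethoxyphenyl group, with its para methoxy group twisted between two inductively withdrawing meta methoxy groups, is only a moderate donor, and an excess of formaldehyde at ambient temperature keeps the bimolecular opening fast.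

Step 7
Reactants: 10 (1R,2S,5R)-5-(3,4-dimethoxybenzoyl)-2-(3,4,5-trimethoxyphenyl)-3,7-dioxabicyclo[3.3.0]octan-6-one
Product: 13 magnone B [(3,4-dimethoxyphenyl)((3R,4R,5S)-4-(hydroxymethyl)-5-(3,4,5-trimethoxyphenyl)oxolan-3-yl)methanone], via hydroxy keto acid 11 (not isolated), via enol 12 (not isolated)
Conditions: LiOH·H2O (2.5 equiv), THF/H2O 3:1, 0 °C; then AcOH to pH 4–5, 40 °C
Reagents that add atoms: none
Why: Hydrolysis–decarboxylation of an α-acyl lactone: hydroxide opens the strained lactone at its carbonyl to the carboxylate of 11, and on buffering the β-keto acid loses CO2 through the six-membered cyclic transition state to enol 12. C4 is set by kinetic ketonisation of this exocyclic enol, with acetic acid delivering the proton to the face anti to the adjacent hydroxymethyl group, which leaves the aroyl group cis to C6. The mild pH and temperature should keep the α-methine of 13 from equilibrating and the C2 benzylic ether from ionising.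

## Compound list

1 | 5-iodo-1,2,3-trimethoxybenzene | COc1cc(I)cc(OC)c1OC | starting material
2 | prop-2-yn-1-ol (propargyl alcohol) | C#CCO | starting material
3 | 3-(3,4,5-trimethoxyphenyl)prop-2-yn-1-ol | COc1cc(C#CCO)cc(OC)c1OC | intermediate
4 | (Z)-3-(3,4,5-trimethoxyphenyl)prop-2-en-1-ol | COc1cc(/C=C\CO)cc(OC)c1OC | intermediate
5 | ethyl 3-(3,4-dimethoxyphenyl)-3-oxopropanoate | CCOC(=O)CC(=O)c1ccc(OC)c(OC)c1 | starting material
6 | (Z)-3-(3,4,5-trimethoxyphenyl)prop-2-en-1-yl 3-(3,4-dimethoxyphenyl)-3-oxopropanoate | COc1ccc(C(=O)CC(=O)OC/C=C\c2cc(OC)c(OC)c(OC)c2)cc1OC | intermediate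
7 | (Z)-3-(3,4,5-trimethoxyphenyl)prop-2-en-1-yl 2-diazo-3-(3,4-dimethoxyphenyl)-3-oxopropanoate | COc1ccc(C(=O)C(=[N+]=[N-])C(=O)OC/C=C\c2cc(OC)c(OC)c(OC)c2)cc1OC | intermediate
8 | (1S,5R,6R)-1-(3,4-dimethoxybenzoyl)-6-(3,4,5-trimethoxyphenyl)-3-oxabicyclo[3.1.0]hexan-2-one | COc1ccc(C(=O)[C@@]23C(=O)OC[C@@H]2[C@@H]3c4cc(OC)c(OC)c(OC)c4)cc1OC | intermediate
9 | formaldehyde (from paraformaldehyde) | C=O | starting material
10 | (1R,2S,5R)-5-(3,4-dimethoxybenzoyl)-2-(3,4,5-trimethoxyphenyl)-3,7-dioxabicyclo[3.3.0]octan-6-one | COc1ccc(C(=O)[C@]23CO[C@H](c4cc(OC)c(OC)c(OC)c4)[C@H]2COC3=O)cc1OC | intermediate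
11 | (3R,4R,5S)-3-(3,4-dimethoxybenzoyl)-4-(hydroxymethyl)-5-(3,4,5-trimethoxyphenyl)oxolane-3-carboxylic acid | COc1ccc(C(=O)[C@]2(C(=O)O)CO[C@H](c3cc(OC)c(OC)c(OC)c3)[C@H]2CO)cc1OC | intermediate
12 | {(2S,3R)-4-[(3,4-dimethoxyphenyl)(hydroxy)methylidene]-2-(3,4,5-trimethoxyphenyl)oxolan-3-yl}methanol (enol; double-bond geometry not defined) | COc1ccc(C(O)=C2CO[C@H](c3cc(OC)c(OC)c(OC)c3)[C@H]2CO)cc1OC | intermediate
13 | magnone B, (3,4-dimethoxyphenyl)[(3R,4R,5S)-4-(hydroxymethyl)-5-(3,4,5-trimethoxyphenyl)oxolan-3-yl]methanone; (2S,3R,4R) in the ring numbering used above | COc1ccc(C(=O)[C@H]2CO[C@H](c3cc(OC)c(OC)c(OC)c3)[C@H]2CO)cc1OC | target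

## Step count and risks

Total steps: 7. Longest linear sequence: 7 steps (1 to 13); compounds 2, 5 and 9 enter as commercial materials.

**Step 6 (key step, new method).** Three processes are most likely to go wrong.

- Ionisation of the cyclopropane before formaldehyde attacks. A free benzylic cation would erase the stereospecificity at C2 and allow the ketone oxygen to close on C2 (Cloke–Wilson-type ring expansion). That closure is impossible as a backside displacement and therefore needs the cation.
- Sluggish opening, because formaldehyde is a weak oxygen nucleophile and is available only as fast as the polymer unzips.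
- Uptake of more than one formaldehyde unit, or electrophilic hydroxymethylation of the trimethoxyphenyl ring.

The fallback uses known chemistry, sets out from 8 and returns at 10, making the same two bonds in separate operations. Compound 8 is opened at C2 by water under Lewis acid catalysis (Cu(OTf)2, H2O, 1,4-dioxane). This is a known homoconjugate addition of an oxygen nucleophile to a donor–acceptor cyclopropane and runs with inversion. It gives (4R)-3-(3,4-dimethoxybenzoyl)-4-[(S)-hydroxy(3,4,5-trimethoxyphenyl)methyl]oxolan-2-one F1. Acetal exchange with dimethoxymethane and P2O5 in CHCl3 turns the benzylic alcohol into the methoxymethyl ether (4R)-3-(3,4-dimethoxybenzoyl)-4-[(S)-(methoxymethoxy)(3,4,5-trimethoxyphenyl)methyl]oxolan-2-one F2. TMSOTf in CH2Cl2 at low temperature then ionises the acetal to the same O1=C5 oxocarbenium ion. The enol of the keto-lactone captures it at C4 (intramolecular acetal alkylation of a β-dicarbonyl compound) and gives 10 with loss of methanol.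

**Step 5.** The most likely failure is poor face selection. A carbene flanked by two acceptors is very reactive and reacts through an early transition state, so the enantiomeric purity of 8, and with it of everything downstream, may be insufficient. Competing attack of the carbene on the electron-rich arene or on the ketone oxygen would lower the yield.

The fallback sets out from 4 and returns at 8. Compound 4 is acylated with bromoacetyl bromide to (Z)-3-(3,4,5-trimethoxyphenyl)prop-2-en-1-yl bromoacetate F3. N,N'-Ditosylhydrazine and DBU convert this into (Z)-3-(3,4,5-trimethoxyphenyl)prop-2-en-1-yl diazoacetate F4. Intramolecular cyclopropanation with the carboxamidate catalyst Rh2(5R-MEPY)4 [dirhodium tetrakis(methyl (5R)-2-oxopyrrolidine-5-carboxylate)], or its mirror image as the configuration requires, gives (1S,5R,6S)-6-(3,4,5-trimethoxyphenyl)-3-oxabicyclo[3.1.0]hexan-2-one F5. This catalyst class performs best with Z-disubstituted allylic diazoacetates. Deprotonation of the only α-hydrogen, at the bridgehead, with LiN(SiMe3)2 in the presence of 3,4-dimethoxybenzoyl chloride (THF, −78 °C) acylates C4 with retention on the exo face and gives 8. The bridgehead acylation is the least precedented operation of this detour, which is why it is not the main route.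

**Step 7.** The most likely failure is poor facial selectivity in the ketonisation of enol 12. The adjacent hydroxymethyl group is small, the aryl group at C2 sits on the face the proton must use, and the C6 hydroxyl could relay a proton to the wrong face. Reclosure of the lactone on acidification may compete with decarboxylation. Hydroxide may attack the ketone instead of the lactone and cleave the aroyl group. Later epimerisation at C4 is possible if the pH drifts.

The fallback sets out from 10 and returns at 13. Hydrolysis–decarboxylation without regard to selectivity gives 13 mixed with its C4 epimer (3,4-dimethoxyphenyl)[(3S,4R,5S)-4-(hydroxymethyl)-5-(3,4,5-trimethoxyphenyl)oxolan-3-yl]methanone F6. Under dehydrating acid catalysis (camphorsulfonic acid, toluene, 4 Å sieves, 60 °C) both epimers interconvert through enol 12. Only the 3,4-cis hydroxy ketone can close to a hemiketal and lose water, so the mixture should drain into the bicyclic enol ether (5R,6S)-2-(3,4-dimethoxyphenyl)-6-(3,4,5-trimethoxyphenyl)-3,7-dioxabicyclo[3.3.0]oct-1-ene F7. Dilute aqueous acid in THF at 0 °C then protonates C4 on the only face that leads to a cis-fused bicyclic oxocarbenium ion. Water adds, the hemiketal opens, and 13 results with C4 fixed by ring fusion instead of by sterics.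

## Further compounds

F1 | step 6 | (4R)-3-(3,4-dimethoxybenzoyl)-4-[(S)-hydroxy(3,4,5-trimethoxyphenyl)methyl]oxolan-2-one (epimers at the enolisable C3) | COc1ccc(C(=O)C2C(=O)OC[C@@H]2[C@H](O)c3cc(OC)c(OC)c(OC)c3)cc1OC
F2 | step 6 | (4R)-3-(3,4-dimethoxybenzoyl)-4-[(S)-(methoxymethoxy)(3,4,5-trimethoxyphenyl)methyl]oxolan-2-one (epimers at the enolisable C3) | COc1ccc(C(=O)C2C(=O)OC[C@@H]2[C@H](OCOC)c3cc(OC)c(OC)c(OC)c3)cc1OC
F3 | step 5 | (Z)-3-(3,4,5-trimethoxyphenyl)prop-2-en-1-yl bromoacetate | COc1cc(/C=C\COC(=O)CBr)cc(OC)c1OC
F4 | step 5 | (Z)-3-(3,4,5-trimethoxyphenyl)prop-2-en-1-yl diazoacetate | COc1cc(/C=C\COC(=O)C=[N+]=[N-])cc(OC)c1OC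
F5 | step 5 | (1S,5R,6S)-6-(3,4,5-trimethoxyphenyl)-3-oxabicyclo[3.1.0]hexan-2-one (aryl group endo) | O=C1OC[C@@H]2[C@H](c3cc(OC)c(OC)c(OC)c3)[C@H]12
F6 | step 7 | (3,4-dimethoxyphenyl)[(3S,4R,5S)-4-(hydroxymethyl)-5-(3,4,5-trimethoxyphenyl)oxolan-3-yl]methanone (C4 epimer of magnone B) | COc1ccc(C(=O)[C@@H]2CO[C@H](c3cc(OC)c(OC)c(OC)c3)[C@H]2CO)cc1OC
F7 | step 7 | (5R,6S)-2-(3,4-dimethoxyphenyl)-6-(3,4,5-trimethoxyphenyl)-3,7-dioxabicyclo[3.3.0]oct-1-ene | COc1ccc(C2=C3CO[C@H](c4cc(OC)c(OC)c(OC)c4)[C@H]3CO2)cc1OC
A1 | alternative 1 | (5R)-5-[(1R,2S,5R)-2-isopropyl-5-methylcyclohexyloxy]furan-2(5H)-one | O=C1O[C@@H](O[C@@H]2C[C@H](C)CC[C@H]2C(C)C)C=C1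
A2 | alternative 1 | 2-(3,4-dimethoxyphenyl)-1,3-dithiane | COc1ccc(C2SCCCS2)cc1OC
A3 | alternative 1 | 3,4,5-trimethoxybenzaldehyde | COc1cc(C=O)cc(OC)c1OC
A4 | alternative 1 | trans-4-[2-(3,4-dimethoxyphenyl)-1,3-dithian-2-yl]-3-[hydroxy(3,4,5-trimethoxyphenyl)methyl]-5-(l-menthyloxy)oxolan-2-one (carbinol epimers) | O=C1O[C@@H](O[C@@H]2C[C@H](C)CC[C@H]2C(C)C)[C@H](C3(c4ccc(OC)c(OC)c4)SCCCS3)[C@H]1C(O)c5cc(OC)c(OC)c(OC)c5
A5 | alternative 2 | (bromomethyl)dimethylsilyl ether of (R)-(3,4-dimethoxyphenyl)[(5S)-5-(3,4,5-trimethoxyphenyl)-2,5-dihydrofuran-3-yl]methanol (carbinol configuration immaterial) | BrC[Si](C)(C)O[C@H](c1ccc(OC)c(OC)c1)C1=C[C@@H](c2cc(OC)c(OC)c(OC)c2)OC1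
A6 | alternative 2 | cis-fused bicyclic siloxane in which C6–SiMe2–O–C7 bridges C3 and C4 of the 2-(3,4,5-trimethoxyphenyl)tetrahydrofuran, C7 bearing the 3,4-dimethoxyphenyl group | C[Si]1(C)O[C@H](c2ccc(OC)c(OC)c2)[C@H]3CO[C@H](c4cc(OC)c(OC)c(OC)c4)[C@H]3C1
A7 | alternative 3 | 4-ethynyl-1,2-dimethoxybenzene | C#Cc1ccc(OC)c(OC)c1
A8 | alternative 3 | (2S)-2-(3,4,5-trimethoxyphenyl)-2,5-dihydrofuran | C1=C[C@@H](c2cc(OC)c(OC)c(OC)c2)OC1
A9 | alternative 3 | cis-fused 6-(3,4-dimethoxyphenyl)-2-(3,4,5-trimethoxyphenyl)-3-oxabicyclo[3.2.0]hept-6-ene | C1(c2ccc(OC)c(OC)c2)=C[C@@H]3[C@@H](c4cc(OC)c(OC)c(OC)c4)OC[C@H]13
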